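Rem (assumption on the chemistry): all bicyclic compounds are numbered as in labdane (decalin C1–C10; chain C11–C12–C13–C16 on C9; C17 exocyclic on C8; C18 = α-methyl and C19 = β-carbon on C4; C20 = methyl on C10), and α/β refer to the usual drawing with C20 β.

## Structural features

The target 20 is a 14,15-dinorlabdane: a trans-fused decalin (ring A = C1–C5/C10, ring B = C5–C10) with a 3-oxobutyl chain on C9 and an exocyclic methylene (C17) on C8. It has six stereocentres, (2R,4S,5R,7R,9R,10S). Four of them (C4, C5, C10, C9) are contiguous; C4 and C10 are quaternary, 1,3-related, and carry their β-substituents (C19, C20) both axial. C4 bears the α-methyl C18 and the β-axial acetoxymethyl C19; C2 bears an equatorial 2α-hydroxyl and C7 an axial, allylic 7α-hydroxyl. The fragile groups are the secondary allylic alcohol next to the 8(17)-alkene (allylic transposition in acid, over-oxidation to the enone), the primary acetate (base, hydride) and the enolisable methyl ketone. The real difficulty is the C4–C5–C10–C9 array with two quaternary carbons, combined with three oxygen functions of which only O19 is acylated. The key step exploits the C19–C4–C3 unit: with C19 as an ester and C3 as a ketone it is a β-keto ester whose C4 radical can close ring A onto C5 and ring B from C10 onto C9, and the radical left at C8 can lose a C17 hydrogen to give the 8(17)-methylene directly. The price is that the ring A oxygen then sits on C3 and not on C2, which must be repaired afterwards.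

## Logic of the disconnections

20 ⇒ 19. The C13 ketal C–O bonds and the O2–Si bond are the last to be cleaved. The methyl ketone and the 2-hydroxyl must stay silent through enolate, hydride, radical and oxidation chemistry. The demand is one acid treatment mild enough for the allylic alcohol and the acetate.

19 ⇒ 18. The C7–O bond is cut. The allylic alcohol is the most fragile group and is therefore made last, by allylic oxidation of the 8(17)-alkene. 18 then has a single reactive site; the forward step must choose C7 over C9 and deliver oxygen to the α-face.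

18 ⇒ 17 ⇒ 15 ⇒ 14. The acetyl–O19 bond is cut and the C3–O bond is put back. The 3β,19-diol of 14 comes from one reduction of a β-keto ester, and its 1,3-relationship allows a cyclic thionocarbonate. The hindered C3 oxygen can then be removed by radical fragmentation while O19 emerges as the only free hydroxyl, so the acetylation needs no selectivity. The demand is fragmentation toward the secondary C3 radical.

14 ⇒ 13 ⇒ 12 ⇒ 10. The C2–O bond is cut; C3 returns to the ketone and C19 to the ester. In 10 the C3 ketone activates only C2, because C4 is quaternary. A 2-oxo intermediate is deliberately avoided: hydride would attack such a ketone from the α-face, away from the two β-axial groups on C4 and C10, and give the axial 2β-alcohol. The oxygen is therefore introduced at C2 with the 2α configuration already in place, and C3 is deoxygenated. The demand is α-face attack on the enolate.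

10 ⇒ 9. The C4–C5 and C9–C10 bonds are cut and a hydrogen is returned to C17. This removes both rings and four stereocentres at once. 9 contains two E-alkenes; it is a dienyl β-keto ester, and three C=C bonds are counted only in its enol form. The forward step needs a chair–chair fold, face selection at C4 by the ester auxiliary and a termination that gives the exocyclic alkene.

9 ⇒ 4 + 7. The C1–C2 bond is cut between the terminal carbon of the keto ester and an allylic carbon. The route becomes convergent, and the auxiliary is carried by the small fragment. The demand is alkylation at the terminal carbon of a dianion, by direct displacement, with the C13 ketone masked.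

7 ⇒ 5 + 6. The ester C–O bond is cut; this needs transesterification with a hindered secondary alcohol.

4 ⇒ 3 ⇒ 2 ⇒ 1. The C–Br bond, the allylic C–O bond and the ketal C–O bonds are cut. The forward demand is oxidation of only the terminal E-methyl group of a diene with retention of alkene geometry.

## Other disconnections considered

Alternative 1: The cut is C9–C10, with C9–C20 as a temporary bond. In the forward direction diazoketone A1 (ring A with an exocyclic C10=C20 methylene and a C6–C7–C8(=O)–C9HN2 arm on C5) would be treated with Rh2(OAc)4. The rhodium carbenoid at C9 would add across C10=C20 to give cyclopropyl ketone A2. Dissolving-metal opening of the C9–C20 bond would later reveal the C20 methyl group and a C8/C9 enolate for attachment of C11–C13.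
- In favour: the tether delivers the carbenoid intramolecularly and the addition is stereospecific; the enolate formed on opening is regiodefined; the C2 oxygen and the C4 quaternary centre are present from the start.
- Against: A1 already needs C2, C4 and C5 set in enantiopure form; the key step closes one ring and leaves one permanent C–C bond; C–H insertion into the C1 methylene can compete; after A2 the route still needs C9 alkylation, methylenation of a hindered C8 ketone and the C7 oxidation.
- Structure: the alternative is the better plan at C2 (no relocation of oxygen) and the equal at the C8 carbonyl/methylene stage; the chosen plan is better at C4, C5, C10 and C9, which it sets together.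
- Mechanism: a tether-controlled carbenoid addition is at least as dependable as auxiliary control over a free radical, but the regiochemistry of the cyclopropane opening is an extra demand.
- Step economy: worse; ring A must be built stereoselectively first, so the count should clearly exceed the 14 steps of the chosen plan.

Alternative 2: The cut is C3–C4, with ring A closed last and C18 derived from an alkene carbon. Z-vinyl iodide A3 (ring B ketone with a CH2–CH=CHI arm on C10 and a 3-silyloxyprop-1-en-2-yl group on C5) would react with Pd(OAc)2/PPh3 and HCO2Na. Zerovalent palladium would insert into C3–I, C3 would add to C4 in a 6-exo carbopalladation, and formate would reduce the neopentyl C18–Pd bond to give A4.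
- In favour: no β-hydrogen is available, so termination is clean; the ring B stereocentres come from the chiral pool; the 2,3-alkene of A4 could be hydroborated at C2 from the α-face while C8 is still a carbonyl carbon. This is a shorter and more direct way to 2α-OH than hydroxylation and C3 deoxygenation, and here the alternative is the better plan.
- Against: the C4 configuration depends on which alkene face inserts, and the required product puts the silyloxymethyl group in the congested β-axial position syn to C20; A3 needs a long relay including the quaternary C10; C8 methylenation and C7 oxidation remain.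
- Structure: equal in delivering an oxidised C19 on the quaternary carbon; the chosen plan places C19 axial through an intrinsic preference of the radical.
- Mechanism: two-electron organopalladium chemistry avoids radical termination problems and an acidic oxidising medium, so it is the equal or the better in functional-group tolerance.
- Step economy: worse, because ring B with three stereocentres must be made first.

Alternative 3: The cut is C8–C9 and C11–C12, with C8–C12 as a temporary bond. Irradiation of dioxinone A5 (ring A with a C10 vinyl group and, through C6–C7, a 2,2-dimethyl-1,3-dioxin-4-one) would form C8–C9 and C11–C12. K2CO3 in methanol would then open the dioxinone and cleave C8–C12 by retro-aldol (de Mayo sequence) to give keto ester A6.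
- In favour: ring B, the C8 carbonyl and a three-carbon C9 chain arise in one sequence; no oxidant is involved; the C2 oxygen is present from the start, a point on which it is better than the chosen plan.
- Against: A5 needs ring A with C2, C4, C5 and C10 already set, two of them quaternary, so the main difficulty is only moved earlier; the orientation and facial course of the cycloaddition decide C9; the chain ends as a methyl ester and must be turned into the methyl ketone in the presence of the C8 ketone.
- Structure: equal in forming the C9 chain together with ring B; the chosen plan is better because it also forms ring A and both quaternary centres.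
- Mechanism: the triplet biradical cycloaddition is equal or better in chemoselectivity; stereocontrol at C9 is indirect in both plans.
- Step economy: worse.

Key step: step 6

## Route

Step 1
Reactants: 1 geranylacetone [(5E)-6,10-dimethylundeca-5,9-dien-2-one]
Product: 2 2-[(3E)-4,8-dimethylnona-3,7-dien-1-yl]-2-methyl-1,3-dioxolane
Conditions: HOCH2CH2OH, pyridinium p-toluenesulfonate (cat.), benzene, reflux, Dean–Stark
Reagents that add atoms: ethylene glycol, OCCO
Why: Acid-catalysed ketalisation with removal of water; the weak acid leaves the trisubstituted alkenes untouched, and the dioxolane is needed for the dianion, enolate and hydride steps that follow.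

Step 2
Reactants: 2 2-[(3E)-4,8-dimethylnona-3,7-dien-1-yl]-2-methyl-1,3-dioxolane
Product: 3 (2E,6E)-2,6-dimethyl-9-(2-methyl-1,3-dioxolan-2-yl)nona-2,6-dien-1-ol
Conditions: SeO2 (0.2 equiv), t-BuOOH (2 equiv), salicylic acid (cat.), CH2Cl2, 0 °C to rt
Reagents that add atoms: selenium dioxide, O=[Se]=O (catalytic oxygen carrier); tert-butyl hydroperoxide, CC(C)(C)OO (stoichiometric oxygen source)
Why: SeO2 allylic oxidation (ene reaction, then [2,3]-sigmatropic shift) should occur at the terminal trisubstituted alkene on the methyl group trans to the chain and give the E-allylic alcohol; stopping short of full conversion limits enal formation.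

Step 3
Reactants: 3 (2E,6E)-2,6-dimethyl-9-(2-methyl-1,3-dioxolan-2-yl)nona-2,6-dien-1-ol
Product: 4 2-[(3E,7E)-9-bromo-4,8-dimethylnona-3,7-dien-1-yl]-2-methyl-1,3-dioxolane
Conditions: CBr4, PPh3, CH2Cl2, 0 °C
Reagents that add atoms: carbon tetrabromide, BrC(Br)(Br)Br
Why: Appel bromination of a primary allylic alcohol under neutral conditions; displacement at the primary carbon keeps the E geometry and the ketal.

Step 4
Reactants: 5 ethyl 2-methyl-3-oxobutanoate; 6 (1R,2S,5R)-8-phenylmenthol [(1R,2S,5R)-5-methyl-2-(2-phenylpropan-2-yl)cyclohexan-1-ol]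
Product: 7 (1R,2S,5R)-8-phenylmenthyl 2-methyl-3-oxobutanoate (both epimers at the α-carbon)
Conditions: DMAP (0.3 equiv), toluene, reflux, distillation of EtOH
Reagents that add atoms: none
Why: DMAP-promoted transesterification of a β-keto ester, which runs through the acylketene and so tolerates the hindered secondary alcohol; the α-centre is labile and irrelevant because it becomes the radical carbon.

Step 5
Reactants: 7 (1R,2S,5R)-8-phenylmenthyl 2-methyl-3-oxobutanoate; 4 2-[(3E,7E)-9-bromo-4,8-dimethylnona-3,7-dien-1-yl]-2-methyl-1,3-dioxolane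
Product: 9 (1R,2S,5R)-8-phenylmenthyl (6E,10E)-2,6,10-trimethyl-13-(2-methyl-1,3-dioxolan-2-yl)-3-oxotrideca-6,10-dienoate, via sodium lithium dienolate 8 (not isolated)
Conditions: NaH, THF, 0 °C; n-BuLi, 0 °C; 4, 0 °C to rt; aq. NH4Cl
Reagents that add atoms: none
Why: Acetoacetate dianion alkylation: the second, more basic carbanion at the terminal methyl group attacks the primary allylic bromide by SN2 without allylic transposition and joins C2 to C1.

Step 6
Reactants: 9 (1R,2S,5R)-8-phenylmenthyl (6E,10E)-2,6,10-trimethyl-13-(2-methyl-1,3-dioxolan-2-yl)-3-oxotrideca-6,10-dienoate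
Product: 10 (1R,2S,5R)-8-phenylmenthyl 13,13-ethylenedioxy-3-oxo-14,15-dinorlabd-8(17)-en-19-oate (5α-H, 9α-H, 10β-methyl, 4β-ester)
Conditions: Mn(OAc)3·2H2O (2.2 equiv), Cu(OAc)2·H2O (0.5 equiv), NaOAc (2 equiv), degassed AcOH, 20 °C
Reagents that add atoms: none
Why: This is an oxidative free-radical polyene cyclisation of an α-methyl β-keto ester with Mn(OAc)3 and Cu(OAc)2, a known reaction type that includes 8-phenylmenthyl esters: trivalent manganese oxidises the manganese enolate of 9 to the electrophilic C4 radical. Ring A closes by 6-endo-trig attack of C4 on C5 and ring B by 6-endo-trig attack of the tertiary C10 radical on C9; in both closures attack at the less substituted alkene carbon leaves a tertiary radical. Divalent copper captures the tertiary C8 radical and the organocopper species loses a C17 hydrogen to give the less substituted 8(17)-alkene, while Mn(OAc)3 returns the monovalent copper to the divalent state. C5 and C10 are controlled by the E geometry of the C5–C10 alkene in a chair fold (trans fusion, C20 axial), and C9 by the E geometry of the C8–C9 alkene in the second chair (C11 equatorial, β). At C4 the relative configuration comes from the free, non-chelated radical, in which the ester carbon lies anti to the ketone oxygen and therefore ends axial (C19 β, cis to C20). The absolute sense comes from the auxiliary: with the ester in its usual s-cis conformation the phenyl ring covers one face of the planar radical, and C5 should add to the open Re face at C4 (ester > ketone > methyl), which corresponds to the (4R,5R,9S,10R) core of 10. The step needs face selectivity at C4, endo regioselectivity and Hofmann-type termination; these are secured by the auxiliary, by the trisubstituted E-alkenes and by the copper salt, in that order. No Lewis acid is added, because chelation would turn the ester syn to the ketone oxygen and favour the C4 epimer, and NaOAc buffers the acetic acid so that the dioxolane is kept.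

Step 7
Reactants: 10 (1R,2S,5R)-8-phenylmenthyl 13,13-ethylenedioxy-3-oxo-14,15-dinorlabd-8(17)-en-19-oate
Product: 12 (1R,2S,5R)-8-phenylmenthyl 13,13-ethylenedioxy-2α-hydroxy-3-oxo-14,15-dinorlabd-8(17)-en-19-oate, via potassium enolate 11 (not isolated)
Conditions: KN(SiMe3)2, THF, −78 °C; 2-(phenylsulfonyl)-3-phenyloxaziridine, −78 °C; AcOH
Reagents that add atoms: 2-(phenylsulfonyl)-3-phenyloxaziridine, O=S(=O)(c1ccccc1)N1OC1c1ccccc1
Why: Enolate hydroxylation with an N-sulfonyloxaziridine (Davis oxidation); C2 is the only enolisable position of the C3 ketone, and the oxidant should add to the α-face, away from the β-axial C19 ester and C20 methyl, giving the equatorial 2α-alcohol, which is also the more stable epimer.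

Step 8
Reactants: 12 (1R,2S,5R)-8-phenylmenthyl 13,13-ethylenedioxy-2α-hydroxy-3-oxo-14,15-dinorlabd-8(17)-en-19-oate
Product: 13 (1R,2S,5R)-8-phenylmenthyl 2α-(tert-butyldimethylsilyloxy)-13,13-ethylenedioxy-3-oxo-14,15-dinorlabd-8(17)-en-19-oate
Conditions: TBSCl, imidazole, DMF, rt
Reagents that add atoms: tert-butyldimethylsilyl chloride, CC(C)(C)[Si](C)(C)Cl
Why: Silylation of the unhindered equatorial alcohol under weakly basic conditions that should not isomerise the α-ketol; the silyl ether marks O2 so that O19 can later be acetylated alone.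

Step 9
Reactants: 13 (1R,2S,5R)-8-phenylmenthyl 2α-(tert-butyldimethylsilyloxy)-13,13-ethylenedioxy-3-oxo-14,15-dinorlabd-8(17)-en-19-oate
Product: 14 2α-(tert-butyldimethylsilyloxy)-13,13-ethylenedioxy-14,15-dinorlabd-8(17)-ene-3β,19-diol
Conditions: LiAlH4, THF, 0 °C to 50 °C; Fieser work-up
Reagents that add atoms: none
Why: Hydride reduction of ketone and ester; hydride should reach C3 axially from the α-face, away from the β-axial C19 group, to give the equatorial 3β-alcohol (gauche to C19), and the hindered ester is taken to the primary alcohol with release of 6 for recovery.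

Step 10
Reactants: 14 2α-(tert-butyldimethylsilyloxy)-13,13-ethylenedioxy-14,15-dinorlabd-8(17)-ene-3β,19-diol
Product: 15 3β,19-cyclic thionocarbonate of 14 (six-membered ring O3–C(=S)–O19)
Conditions: 1,1'-thiocarbonyldiimidazole, DMAP (cat.), toluene, 90 °C
Reagents that add atoms: 1,1'-thiocarbonyldiimidazole, S=C(n1ccnc1)n1ccnc1
Why: Cyclic thionocarbonate formation from a 1,3-diol; the primary O19 is thioacylated first and the ring then closes intramolecularly onto the hindered O3, which an external reagent would reach only with difficulty.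

Step 11
Reactants: 15 3β,19-cyclic thionocarbonate of 14
Product: 17 2α-(tert-butyldimethylsilyloxy)-13,13-ethylenedioxy-14,15-dinorlabd-8(17)-en-19-ol, via stannyl thiocarbonate 16 (not isolated)
Conditions: Bu3SnH, AIBN (cat.), toluene, 110 °C; then aq. K2CO3, MeOH, rt
Reagents that add atoms: none
Why: Barton-type radical deoxygenation of a cyclic thionocarbonate: the stannyl radical adds to sulfur and β-scission should break the C3–O bond, which gives a secondary radical and relieves strain at the neopentyl position, whereas the other path would give a primary radical; hydrogen transfer from Bu3SnH and hydrolysis of the S-stannyl thiocarbonate leave C3 as CH2 and O19 free.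

Step 12
Reactants: 17 2α-(tert-butyldimethylsilyloxy)-13,13-ethylenedioxy-14,15-dinorlabd-8(17)-en-19-ol
Product: 18 19-acetoxy-2α-(tert-butyldimethylsilyloxy)-13,13-ethylenedioxy-14,15-dinorlabd-8(17)-ene
Conditions: Ac2O, pyridine, DMAP (cat.), CH2Cl2, rt
Reagents that add atoms: acetic anhydride, CC(=O)OC(C)=O
Why: DMAP-catalysed acetylation of the only free hydroxyl group, so no selectivity is required.

Step 13
Reactants: 18 19-acetoxy-2α-(tert-butyldimethylsilyloxy)-13,13-ethylenedioxy-14,15-dinorlabd-8(17)-ene
Product: 19 19-acetoxy-2α-(tert-butyldimethylsilyloxy)-13,13-ethylenedioxy-14,15-dinorlabd-8(17)-en-7α-ol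
Conditions: SeO2 (0.5 equiv), t-BuOOH (2 equiv), CH2Cl2, 0 °C to rt
Reagents that add atoms: selenium dioxide, O=[Se]=O (oxygen carrier); tert-butyl hydroperoxide, CC(C)(C)OO (stoichiometric oxygen source)
Why: SeO2 allylic oxidation (ene reaction, then [2,3]-sigmatropic shift) of the exocyclic alkene should go to the ring CH2 at C7 in preference to the CH at C9; the axial 7α-hydrogen is aligned with the π-system and the shift returns oxygen to the same α-face, giving the axial 7α-alcohol with the 8(17)-alkene restored.

Step 14
Reactants: 19 19-acetoxy-2α-(tert-butyldimethylsilyloxy)-13,13-ethylenedioxy-14,15-dinorlabd-8(17)-en-7α-ol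
Product: 20 19-acetoxy-2α,7α-dihydroxy-14,15-dinorlabd-8(17)-en-13-one, (2R,4S,5R,7R,9R,10S)
Conditions: 48% aq. HF, MeCN, 0 °C to rt
Reagents that add atoms: water, O
Why: Acid hydrolysis of the dioxolane and of the secondary silyl ether in one operation; HF is a weak acid with a poorly nucleophilic counter-ion, so the allylic alcohol should not ionise and the acetate should not be hydrolysed.

## Compound list

1 | geranylacetone, (5E)-6,10-dimethylundeca-5,9-dien-2-one | CC(C)=CCC/C(C)=C/CCC(C)=O | starting material
2 | 2-[(3E)-4,8-dimethylnona-3,7-dien-1-yl]-2-methyl-1,3-dioxolane | CC(C)=CCC/C(C)=C/CCC1(C)OCCO1 | intermediate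
3 | (2E,6E)-2,6-dimethyl-9-(2-methyl-1,3-dioxolan-2-yl)nona-2,6-dien-1-ol | OC/C(C)=C/CC/C(C)=C/CCC1(C)OCCO1 | intermediate
4 | 2-[(3E,7E)-9-bromo-4,8-dimethylnona-3,7-dien-1-yl]-2-methyl-1,3-dioxolane | BrC/C(C)=C/CC/C(C)=C/CCC1(C)OCCO1 | intermediate
5 | ethyl 2-methyl-3-oxobutanoate | CCOC(=O)C(C)C(C)=O | starting material
6 | (1R,2S,5R)-8-phenylmenthol | CC(C)(c1ccccc1)[C@@H]1CC[C@@H](C)C[C@H]1O | starting material
7 | (1R,2S,5R)-8-phenylmenthyl 2-methyl-3-oxobutanoate (both α-epimers) | CC(=O)C(C)C(=O)O[C@@H]1C[C@H](C)CC[C@H]1C(C)(C)c1ccccc1 | intermediate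
8 | sodium lithium dienolate (dianion) of 7 | [Na+].[Li+].C=C([O-])C(C)=C([O-])O[C@@H]1C[C@H](C)CC[C@H]1C(C)(C)c1ccccc1 | intermediate (not isolated)
9 | (1R,2S,5R)-8-phenylmenthyl (6E,10E)-2,6,10-trimethyl-13-(2-methyl-1,3-dioxolan-2-yl)-3-oxotrideca-6,10-dienoate | CC(C(=O)O[C@@H]1C[C@H](C)CC[C@H]1C(C)(C)c1ccccc1)C(=O)CC/C(C)=C/CC/C(C)=C/CCC2(C)OCCO2 | intermediate
10 | (1R,2S,5R)-8-phenylmenthyl 13,13-ethylenedioxy-3-oxo-14,15-dinorlabd-8(17)-en-19-oate | C=C1CC[C@H]2[C@@](C)(C(=O)O[C@@H]3C[C@H](C)CC[C@H]3C(C)(C)c3ccccc3)C(=O)CC[C@]2(C)[C@H]1CCC1(C)OCCO1 | intermediate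
11 | potassium 2(3)-enolate of 10 | [K+].C=C1CC[C@H]2[C@@](C)(C(=O)O[C@@H]3C[C@H](C)CC[C@H]3C(C)(C)c3ccccc3)C([O-])=CC[C@]2(C)[C@H]1CCC1(C)OCCO1 | intermediate (not isolated)
12 | (1R,2S,5R)-8-phenylmenthyl 13,13-ethylenedioxy-2α-hydroxy-3-oxo-14,15-dinorlabd-8(17)-en-19-oate | C=C1CC[C@H]2[C@@](C)(C(=O)O[C@@H]3C[C@H](C)CC[C@H]3C(C)(C)c3ccccc3)C(=O)[C@H](O)C[C@]2(C)[C@H]1CCC1(C)OCCO1 | intermediate
13 | (1R,2S,5R)-8-phenylmenthyl 2α-(tert-butyldimethylsilyloxy)-13,13-ethylenedioxy-3-oxo-14,15-dinorlabd-8(17)-en-19-oate | C=C1CC[C@H]2[C@@](C)(C(=O)O[C@@H]3C[C@H](C)CC[C@H]3C(C)(C)c3ccccc3)C(=O)[C@H](O[Si](C)(C)C(C)(C)C)C[C@]2(C)[C@H]1CCC1(C)OCCO1 | intermediate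
14 | 2α-(tert-butyldimethylsilyloxy)-13,13-ethylenedioxy-14,15-dinorlabd-8(17)-ene-3β,19-diol | C=C1CC[C@H]2[C@@](C)(CO)[C@@H](O)[C@H](O[Si](C)(C)C(C)(C)C)C[C@]2(C)[C@H]1CCC1(C)OCCO1 | intermediate
15 | 3β,19-cyclic thionocarbonate of 14 | C=C1CC[C@H]2[C@@](C)(COC(=S)O3)[C@@H]3[C@H](O[Si](C)(C)C(C)(C)C)C[C@]2(C)[C@H]1CCC1(C)OCCO1 | intermediate
16 | O-(C19) S-(tributylstannyl) thiocarbonate of 17 | C=C1CC[C@H]2[C@@](C)(COC(=O)S[Sn](CCCC)(CCCC)CCCC)C[C@H](O[Si](C)(C)C(C)(C)C)C[C@]2(C)[C@H]1CCC1(C)OCCO1 | intermediate (not isolated)
17 | 2α-(tert-butyldimethylsilyloxy)-13,13-ethylenedioxy-14,15-dinorlabd-8(17)-en-19-ol | C=C1CC[C@H]2[C@@](C)(CO)C[C@H](O[Si](C)(C)C(C)(C)C)C[C@]2(C)[C@H]1CCC1(C)OCCO1 | intermediate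
18 | 19-acetoxy-2α-(tert-butyldimethylsilyloxy)-13,13-ethylenedioxy-14,15-dinorlabd-8(17)-ene | C=C1CC[C@H]2[C@@](C)(COC(C)=O)C[C@H](O[Si](C)(C)C(C)(C)C)C[C@]2(C)[C@H]1CCC1(C)OCCO1 | intermediate
19 | 19-acetoxy-2α-(tert-butyldimethylsilyloxy)-13,13-ethylenedioxy-14,15-dinorlabd-8(17)-en-7α-ol | C=C1[C@H](O)C[C@H]2[C@@](C)(COC(C)=O)C[C@H](O[Si](C)(C)C(C)(C)C)C[C@]2(C)[C@H]1CCC1(C)OCCO1 | intermediate
20 | 19-acetoxy-2α,7α-dihydroxy-14,15-dinorlabd-8(17)-en-13-one | C=C1[C@H](O)C[C@H]2[C@@](C)(COC(C)=O)C[C@H](O)C[C@]2(C)[C@H]1CCC(C)=O | target

## Step count and least certain steps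

Total: 14 steps. Longest linear sequence: 13 steps (1 to 20 through steps 1–3 and 5–14; step 4 is the side branch).

**Step 6 (key step).** The most likely failure is insufficient or reversed face discrimination at C4. The radical is free, the ester can rotate about the C4–C19 bond, and the two rotamers expose opposite faces to the open side of the auxiliary. Interrupted cyclisation, endocyclic alkene formation and partial loss of the ketal in acetic acid are lesser risks. The fallback exchanges the stereocontrolling unit for its mirror image; it sets out from 5 and 4 and returns at 14. 5 would be transesterified (DMAP, toluene, reflux) with (1S,2R,5S)-8-phenylmenthol F1 to (1S,2R,5S)-8-phenylmenthyl 2-methyl-3-oxobutanoate F2. Its dianion would be alkylated with 4 to the dienyl keto ester F3. Cyclisation with Mn(OAc)3/Cu(OAc)2 would give the 3-oxo 19-ester F4 with the decalin core of 10. Hydroxylation as in step 7 would give the 2α-hydroxy ketone F5, silylation the 2α-silyl ether F6, and LiAlH4 would convert F6 into 14 with release of F1.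

**Step 11.** The risk is fragmentation in the wrong direction (C19–O in place of C3–O), or reduction of the thiocarbonyl group without ring opening, because opening of a six-membered thionocarbonate depends on orbital alignment as well as on radical stability. The fallback sets out from 14 and returns at 18. Selective acetylation of the primary hydroxyl (Ac2O, pyridine, 0 °C) would give the 19-acetate 3β-alcohol F7. Phenyl chlorothionoformate with DMAP would give the 3β-O-phenoxythiocarbonyl derivative F8. Barton–McCombie reduction (Bu3SnH, AIBN, toluene, 110 °C) would then give 18 directly, replacing steps 10–12.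

**Step 13.** The risks are over-oxidation to the enone, competing attack at the C9 methine and incomplete α-face selectivity. The fallback sets out from 18 and returns at 19. The oxidation would be driven to the ketone (SeO2/t-BuOOH, then MnO2) to give the 8(17)-en-7-one F9. Reagent-controlled 1,2-reduction with the (S)-methyl-CBS oxazaborolidine and catecholborane, with the alkenyl carbon as the large group, should then give the 7α-alcohol 19.

**Step 9.** The risks are loss or 1,2-migration of the silyl group next to the newly formed C3 alkoxide, and slow reduction of the hindered axial ester. The fallback reverses the order of protection and reduction; it sets out from 12 and returns at 15. LiAlH4 would reduce 12 to the 2α,3β,19-triol F10. 1,1'-Thiocarbonyldiimidazole should react first at the primary O19 and close the six-membered ring onto O3, giving the 2α-hydroxy 3β,19-thionocarbonate F11. Silylation with TBSCl and imidazole would then give 15.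

## Further compounds

F1 | step 6 | (1S,2R,5S)-8-phenylmenthol | CC(C)(c1ccccc1)[C@H]1CC[C@H](C)C[C@@H]1O
F2 | step 6 | (1S,2R,5S)-8-phenylmenthyl 2-methyl-3-oxobutanoate | CC(=O)C(C)C(=O)O[C@H]1C[C@@H](C)CC[C@@H]1C(C)(C)c1ccccc1
F3 | step 6 | (1S,2R,5S)-8-phenylmenthyl (6E,10E)-2,6,10-trimethyl-13-(2-methyl-1,3-dioxolan-2-yl)-3-oxotrideca-6,10-dienoate | CC(C(=O)O[C@H]1C[C@@H](C)CC[C@@H]1C(C)(C)c1ccccc1)C(=O)CC/C(C)=C/CC/C(C)=C/CCC2(C)OCCO2
F4 | step 6 | (1S,2R,5S)-8-phenylmenthyl 13,13-ethylenedioxy-3-oxo-14,15-dinorlabd-8(17)-en-19-oate | C=C1CC[C@H]2[C@@](C)(C(=O)O[C@H]3C[C@@H](C)CC[C@@H]3C(C)(C)c3ccccc3)C(=O)CC[C@]2(C)[C@H]1CCC1(C)OCCO1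
F5 | step 6 | (1S,2R,5S)-8-phenylmenthyl 13,13-ethylenedioxy-2α-hydroxy-3-oxo-14,15-dinorlabd-8(17)-en-19-oate | C=C1CC[C@H]2[C@@](C)(C(=O)O[C@H]3C[C@@H](C)CC[C@@H]3C(C)(C)c3ccccc3)C(=O)[C@H](O)C[C@]2(C)[C@H]1CCC1(C)OCCO1
F6 | step 6 | (1S,2R,5S)-8-phenylmenthyl 2α-(tert-butyldimethylsilyloxy)-13,13-ethylenedioxy-3-oxo-14,15-dinorlabd-8(17)-en-19-oate | C=C1CC[C@H]2[C@@](C)(C(=O)O[C@H]3C[C@@H](C)CC[C@@H]3C(C)(C)c3ccccc3)C(=O)[C@H](O[Si](C)(C)C(C)(C)C)C[C@]2(C)[C@H]1CCC1(C)OCCO1
F7 | step 11 | 19-acetoxy-2α-(tert-butyldimethylsilyloxy)-13,13-ethylenedioxy-14,15-dinorlabd-8(17)-en-3β-ol | C=C1CC[C@H]2[C@@](C)(COC(C)=O)[C@@H](O)[C@H](O[Si](C)(C)C(C)(C)C)C[C@]2(C)[C@H]1CCC1(C)OCCO1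
F8 | step 11 | 3β-O-phenoxythiocarbonyl derivative of F7 | C=C1CC[C@H]2[C@@](C)(COC(C)=O)[C@@H](OC(=S)Oc3ccccc3)[C@H](O[Si](C)(C)C(C)(C)C)C[C@]2(C)[C@H]1CCC1(C)OCCO1
F9 | step 13 | 19-acetoxy-2α-(tert-butyldimethylsilyloxy)-13,13-ethylenedioxy-14,15-dinorlabd-8(17)-en-7-one | C=C1C(=O)C[C@H]2[C@@](C)(COC(C)=O)C[C@H](O[Si](C)(C)C(C)(C)C)C[C@]2(C)[C@H]1CCC1(C)OCCO1
F10 | step 9 | 13,13-ethylenedioxy-14,15-dinorlabd-8(17)-ene-2α,3β,19-triol | C=C1CC[C@H]2[C@@](C)(CO)[C@@H](O)[C@H](O)C[C@]2(C)[C@H]1CCC1(C)OCCO1
F11 | step 9 | 2α-hydroxy 3β,19-cyclic thionocarbonate (desilyl 15) | C=C1CC[C@H]2[C@@](C)(COC(=S)O3)[C@@H]3[C@H](O)C[C@]2(C)[C@H]1CCC1(C)OCCO1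
A1 | alternative 1 | ring A α-diazoketone with exocyclic C10=C20 methylene, 2α-OTBS and 19-OTES | [N-]=[N+]=CC(=O)CC[C@H]1[C@@](C)(CO[Si](CC)(CC)CC)C[C@H](O[Si](C)(C)C(C)(C)C)CC1=C
A2 | alternative 1 | tricyclic cyclopropyl ketone (C9–C10–C20 ring) | O=C1CC[C@H]2[C@@](C)(CO[Si](CC)(CC)CC)C[C@H](O[Si](C)(C)C(C)(C)C)C[C@@]23C[C@@H]13
A3 | alternative 2 | ring B ketone with Z-3-iodoallyl group on C10 and 3-silyloxyprop-1-en-2-yl group on C5 | O=C1CC[C@@H](C(=C)CO[Si](C)(C)C(C)(C)C)[C@](C)(C/C=C\I)[C@H]1CCC1(C)OCCO1
A4 | alternative 2 | 2-ene trans-decalin-8-one with quaternary C4 | O=C1CC[C@H]2[C@@](C)(CO[Si](C)(C)C(C)(C)C)C=CC[C@]2(C)[C@H]1CCC1(C)OCCO1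
A5 | alternative 3 | ring A with C10 vinyl group and C6–C7-linked 2,2-dimethyl-1,3-dioxin-4-one | CC1(C)OC(CC[C@H]2[C@@](C)(CO[Si](CC)(CC)CC)C[C@H](O[Si](C)(C)C(C)(C)C)C[C@]2(C)C=C)=CC(=O)O1
A6 | alternative 3 | 8-oxo trans-decalin with C9 methyl propanoate chain | O=C1CC[C@H]2[C@@](C)(CO[Si](CC)(CC)CC)C[C@H](O[Si](C)(C)C(C)(C)C)C[C@]2(C)[C@H]1CCC(=O)OC
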